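common to all: substrate 0.10 M
- Wednesday's: catalyst 1 mM; added ligand 0.41 mM; temperature 25 °C; run made earlier
- Friday's: catalyst 1 mM; added ligand 0.62 mM; temperature 60 °C; run made earlier
- Tuesday's: catalyst 0.50 mM; added ligand 0.83 mM; temperature 25 °C; run made earlier
- noon: catalyst 1.0 mM; added ligand 0.83 mM; temperature 60 °C; time 15 d
- summer: catalyst 1.0 mM; added ligand 0.83 mM; temperature 90 °C; time 15 d
- autumn: catalyst 1.0 mM; added ligand 0.83 mM; temperature 30 °C; time 15 d

| run | time / d | target / % | isomer of the product / % |
|---|---|---|---|
| Wednesday's | 10.0 | 27.6 | 0 |
| Wednesday's | 25.0 | 22.7 | 0.7 |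
| Wednesday's | 50.0 | 6.4 | 0 |
| Wednesday's | 60.0 | 4.7 | 0 |
| Friday's | 1.67 | 14.5 | 1.4 |
| Friday's | 4.00 | 0.3 | 2.3 |
| Friday's | 8.00 | 0 | 1.9 |
| Friday's | 12.0 | 0 | 1.9 |
| Tuesday's | 10.0 | 21.4 | 0 |
| Tuesday's | 25.0 | 29.5 | 0 |
| Tuesday's | 50.0 | 24.3 | 1.1 |
| Tuesday's | 60.0 | 19.3 | 0 |

(scatter of a reading: 1 percentage point)

- in a conversion other conformer counts as not yet reacted

1. the flask that comes out highest in share of target in all that became target or isomer of the product or over-reaction product, or "all alike" when all lie within 1.5 percentage points (noon / summer / autumn / all alike)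
2. share of target in all that became target or isomer of the product or over-reaction product, noon
3. share of target in all that became target or isomer of the product or over-reaction product, summer
4. share of target in all that became target or isomer of the product or over-reaction product, autumn

The easy step was a division: 0.10 M of substrate over 1.0 mM of catalyst meant 100 turnovers per catalyst charged to make the charge into target, and as many again to carry it on to over-reaction product. So I counted turnovers: if both steps were pseudo-first-order with c(catalyst) held constant, their number at one temperature went as c(catalyst) times time.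

Tuesday's flask at 50.0 d and Wednesday's at 25.0 d had equal counts, and they read 24.3% and 22.7% target, 1.6 percentage points apart against a scatter of 1 point per reading, although their added ligand differed.

But Friday's flask was hotter. It read 14.5% target, falling, at 1.67 d, and Wednesday's flask passed that reading near 33.9 d, so the heat factor from 25 °C to 60 °C read 20.3. Spread evenly over the degrees, that gave 1.54 at 30 °C.

My clock was therefore time, times c(catalyst) over 1 mM, times the heat factor. Autumn's clock reading at its end was 23.1 d, close to the pair above, so I expected about 23.5% target there. Noon's clock read 304 d, far beyond Wednesday's last reading, and summer's read 4010 d, so I expected no target in either. Substrate was not among the readings, so for autumn the clock gave me target, not its share.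

The forecast said autumn, with 0% for noon, 0% for summer and 32% for autumn, holding that “rate scales roughly with catalyst”.

Noon and summer gave 0% and 0%, and autumn came highest with 32.3%.

    catalyst + other conformer → catalyst + isomer of the product (k = 0.870 M⁻¹ min⁻¹, Ea = 63.0 kJ mol⁻¹)
    substrate ⇌ other conformer (K = 0.810, k = 3.10 × 10⁻⁵ min⁻¹, Ea = 123 kJ mol⁻¹, ΔH = −30.0 kJ mol⁻¹)
    catalyst + target → catalyst + over-reaction product (k = 1.50 M⁻¹ min⁻¹, Ea = 72.0 kJ mol⁻¹)
    substrate + catalyst → catalyst + target (k = 1.30 M⁻¹ min⁻¹, Ea = 78.0 kJ mol⁻¹)
    catalyst + added ligand ⇌ idle complex, settled at all times (K = 470 M⁻¹, ΔH = 17.0 kJ mol⁻¹)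
    (constants at 60 °C)

Autumn ended with 24.9% target, while idle complex held 14.9% of the catalyst. At 7.50 d, autumn's clock read 11.5 d, between the 10.0 d of Wednesday's first reading and the 12.5 d of Tuesday's reading at 25.0 d, which gave 27.6% and 29.5% target; autumn then held 30.2% target.

The numbers in the tables stem from a simulated flask from invented constants; noise was put on by code.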